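The route rests on cutting ring C of the flavanone (O1, C2, C3, C4, C4a, C8a; ring A is the fused benzene ring, ring B the 2-phenyl group) at O1–C2 and C3–C4. Because O1 is a phenol oxygen on C8a and C4 is a benzylic carbon on the neighbouring C4a, both bonds can be made at once: a salicylaldehyde dimethyl acetal is ionised by a chiral confined Brønsted acid to a 4-methoxy ortho-quinone methide that takes up styrene, closing ring C and setting C2. The precursor is the acetal of 2-hydroxy-3-prenylbenzaldehyde whose 4-oxygen already carries a 1,1-dimethylpropargyl group, an acid-tolerant mask of the final 1,1-dimethylallyl ether, so that one neutral hydrogenation ends the synthesis.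

Key step: step 6

Remark: which antipode of the confined acid gives the (2S,4S) series cannot be predicted with certainty; the first run shows the sense, and the antipode that furnishes this series is the one used.

Step 1
Reactants: 1 2,4-dihydroxybenzaldehyde; 2 3-chloro-3-methylbut-1-yne
Product: 3 2-hydroxy-4-[(2-methylbut-3-yn-2-yl)oxy]benzaldehyde
Conditions: 2 (1.3 equiv), CuCl2·2H2O (1 mol %), DBU, MeCN, 0 °C to rt
Reagents that add atoms: none
Why: Copper-catalysed propargylic etherification (substitution through a copper acetylide/allenylidene species) should alkylate only the 4-OH, the more acidic phenol, because the 2-OH is held in a hydrogen bond to the aldehyde.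

Step 2
Reactants: 3 2-hydroxy-4-[(2-methylbut-3-yn-2-yl)oxy]benzaldehyde
Product: 4 2-hydroxy-4-[(2-methylbut-3-en-2-yl)oxy]benzaldehyde
Conditions: H2 (1 atm), 5% Pd/CaCO3 poisoned with Pb(OAc)2, quinoline, EtOAc, rt
Reagents that add atoms: none
Why: Lindlar semi-hydrogenation should stop at the terminal alkene and leave the aldehyde and the aryl ether alone.

Step 3
Reactants: 4 2-hydroxy-4-[(2-methylbut-3-en-2-yl)oxy]benzaldehyde
Product: 5 2,4-dihydroxy-3-(3-methylbut-2-en-1-yl)benzaldehyde
Conditions: PhNEt2, 130 °C
Reagents that add atoms: none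
Why: Aromatic Claisen rearrangement: the [3,3] shift should deliver the allyl unit with allylic inversion, as a prenyl group, to C3, the ortho position whose bond to C4 has the higher double-bond character because the 2-OH is chelated to the aldehyde, and tautomerisation restores the phenol.

Step 4
Reactants: 5 2,4-dihydroxy-3-(3-methylbut-2-en-1-yl)benzaldehyde; 2 3-chloro-3-methylbut-1-yne
Product: 6 2-hydroxy-3-(3-methylbut-2-en-1-yl)-4-[(2-methylbut-3-yn-2-yl)oxy]benzaldehyde
Conditions: 2 (1.5 equiv), CuCl2·2H2O (2 mol %), DBU, MeCN, 0 °C to rt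
Reagents that add atoms: none
Why: The same copper-catalysed propargylic etherification as in step 1 should again take the non-chelated 4-OH (para to the aldehyde), since the slim linear copper-bound propargyl electrophile can reach this oxygen despite the neighbouring prenyl group.

Step 5
Reactants: 6 2-hydroxy-3-(3-methylbut-2-en-1-yl)-4-[(2-methylbut-3-yn-2-yl)oxy]benzaldehyde; 7 trimethyl orthoformate
Product: 8 2-(dimethoxymethyl)-6-(3-methylbut-2-en-1-yl)-5-[(2-methylbut-3-yn-2-yl)oxy]phenol
Conditions: 7 (3 equiv), MeOH, TsOH·H2O (1 mol %), 23 °C; then Et3N, evaporate; used crude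
Reagents that add atoms: none
Why: Acid-catalysed acetalisation driven by the orthoformate as water scavenger (methyl formate leaves) should give the open dimethyl acetal in methanol, and the basic quench prevents reversal through the easily formed ortho-hydroxybenzyl cation.

Step 6
Reactants: 8 2-(dimethoxymethyl)-6-(3-methylbut-2-en-1-yl)-5-[(2-methylbut-3-yn-2-yl)oxy]phenol; 9 styrene
Product: 11 (2S,4S)-4-methoxy-8-(3-methylbut-2-en-1-yl)-7-[(2-methylbut-3-yn-2-yl)oxy]-2-phenylchroman, via 4-methoxy ortho-quinone methide 10 (not isolated)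
Conditions: 9 (5 equiv), iIDP acid HN[P(=O)(O2R*)][P(=NSO2CF3)(O2R*)] (R*O2 = 3,3'-bis(2,4,6-triisopropylphenyl)-1,1'-binaphthalene-2,2'-diolate; 5 mol %; the antipode that gives the (2S,4S) chroman), 5 Å MS, toluene, −30 °C
Reagents that add atoms: none
Why: Proposed new method: the confined acid expels one methoxy group of 8 as methanol and leaves the 4-methoxy ortho-quinone methide 10, present as its O-protonated form (a 2-hydroxybenzyl oxocarbenium ion stabilised by the para ether oxygen) hydrogen-bonded and ion-paired to the chiral anion, which takes up styrene in an inverse-electron-demand hetero-Diels–Alder reaction; the closest known reaction types are the achiral acid-promoted coupling of salicylaldehydes, orthoformates and styrenes to cis-4-alkoxy-2-arylchromans and the chiral phosphoric acid or imidodiphosphorimidate catalysed cycloadditions of ortho-quinone methides with styrenes, but an enantioselective variant on an acetal-derived alkoxy quinone methide has not been shown. Ring C is closed by an asynchronous [4+2] cycloaddition (six-membered, C3–C4 formed ahead of O1–C2): the styrene CH2 attacks C4 and the phenolic oxygen captures the benzylic cation developing at C2, which allows only the 2-phenyl regioisomer. C4 is set by the face of the planar cation that the confined anion leaves open, and C2 is set relative to C4 by the half-chair ring closure with phenyl and methoxy both pseudo-equatorial (2,4-cis), so that (4S) carries (2S) with it. The step needs chemoselectivity for styrene over the prenyl alkene of a second molecule, over acid-induced chroman formation from the ortho-prenyl phenol and over cleavage of the tertiary ether; an excess of unhindered styrene, the low temperature, an acid weaker than the imidodiphosphorimidates and the choice of the propargyl (not allyl) ether should secure it, while the sieves bind the methanol. Since C4 is removed later, any trans isomer is separated at this stage so that it cannot dilute the enantiomeric purity at C2.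

Step 7
Reactants: 11 (2S,4S)-4-methoxy-8-(3-methylbut-2-en-1-yl)-7-[(2-methylbut-3-yn-2-yl)oxy]-2-phenylchroman
Product: 12 (2S,4RS)-8-(3-methylbut-2-en-1-yl)-7-[(2-methylbut-3-yn-2-yl)oxy]-2-phenylchroman-4-ol
Conditions: TsOH·H2O (10 mol %), THF/H2O (3:1), 23 °C
Reagents that add atoms: water, O
Why: SN1 solvolysis of the doubly activated benzylic methyl ether: the C4 cation is stabilised by O1 (through C8a) and by the 7-oxygen (para) and should be captured by the large excess of water, while C2–O1, a plain benzyl aryl ether, should not ionise under this mild acid, and the configuration at C4 is irrelevant because C4 becomes the carbonyl carbon.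

Step 8
Reactants: 12 (2S,4RS)-8-(3-methylbut-2-en-1-yl)-7-[(2-methylbut-3-yn-2-yl)oxy]-2-phenylchroman-4-ol
Product: 13 (2S)-8-(3-methylbut-2-en-1-yl)-7-[(2-methylbut-3-yn-2-yl)oxy]-2-phenylchroman-4-one
Conditions: Dess–Martin periodinane (1.3 equiv), pyridine, CH2Cl2, 0 °C to rt
Reagents that add atoms: none
Why: Dess–Martin oxidation of the secondary benzylic alcohol under pyridine-buffered, non-enolising conditions should leave the alkyne, the prenyl alkene and the C2 stereocentre (which is lost only by base-induced ring opening to the chalcone) untouched.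

Step 9
Reactants: 13 (2S)-8-(3-methylbut-2-en-1-yl)-7-[(2-methylbut-3-yn-2-yl)oxy]-2-phenylchroman-4-one
Product: 14 Griffinone C, (2S)-7-[(2-methylbut-3-en-2-yl)oxy]-8-(3-methylbut-2-en-1-yl)-2-phenylchroman-4-one
Conditions: H2 (1 atm), 5% Pd/CaCO3 poisoned with Pb(OAc)2, quinoline, EtOAc, rt; no heating on work-up
Reagents that add atoms: none
Why: Lindlar semi-hydrogenation should add one H2 to the terminal alkyne only, since the trisubstituted prenyl alkene, the aryl ketone and the benzylic C2–O bond are inert on the poisoned catalyst and the neutral medium cannot epimerise C2.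

Compound list
1 | 2,4-dihydroxybenzaldehyde | O=Cc1ccc(O)cc1O | starting material
2 | 3-chloro-3-methylbut-1-yne | C#CC(C)(C)Cl | starting material
3 | 2-hydroxy-4-[(2-methylbut-3-yn-2-yl)oxy]benzaldehyde | O=Cc1ccc(OC(C)(C)C#C)cc1O | intermediate
4 | 2-hydroxy-4-[(2-methylbut-3-en-2-yl)oxy]benzaldehyde | O=Cc1ccc(OC(C)(C)C=C)cc1O | intermediate
5 | 2,4-dihydroxy-3-(3-methylbut-2-en-1-yl)benzaldehyde | O=Cc1ccc(O)c(CC=C(C)C)c1O | intermediate
6 | 2-hydroxy-3-(3-methylbut-2-en-1-yl)-4-[(2-methylbut-3-yn-2-yl)oxy]benzaldehyde | O=Cc1ccc(OC(C)(C)C#C)c(CC=C(C)C)c1O | intermediate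
7 | trimethyl orthoformate | COC(OC)OC | starting material
8 | 2-(dimethoxymethyl)-6-(3-methylbut-2-en-1-yl)-5-[(2-methylbut-3-yn-2-yl)oxy]phenol | COC(OC)c1ccc(OC(C)(C)C#C)c(CC=C(C)C)c1O | intermediate
9 | styrene | C=Cc1ccccc1 | starting material
10 | (6E)-6-(methoxymethylidene)-2-(3-methylbut-2-en-1-yl)-3-[(2-methylbut-3-yn-2-yl)oxy]cyclohexa-2,4-dien-1-one (4-methoxy ortho-quinone methide, not isolated) | CO/C=C1/C(=O)C(CC=C(C)C)=C(OC(C)(C)C#C)C=C1 | intermediate
11 | (2S,4S)-4-methoxy-8-(3-methylbut-2-en-1-yl)-7-[(2-methylbut-3-yn-2-yl)oxy]-2-phenylchroman | CO[C@H]1C[C@@H](c2ccccc2)Oc2c1ccc(OC(C)(C)C#C)c2CC=C(C)C | intermediate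
12 | (2S,4RS)-8-(3-methylbut-2-en-1-yl)-7-[(2-methylbut-3-yn-2-yl)oxy]-2-phenylchroman-4-ol (both C4 epimers) | OC1C[C@@H](c2ccccc2)Oc2c1ccc(OC(C)(C)C#C)c2CC=C(C)C | intermediate
13 | (2S)-8-(3-methylbut-2-en-1-yl)-7-[(2-methylbut-3-yn-2-yl)oxy]-2-phenylchroman-4-one | O=C1C[C@@H](c2ccccc2)Oc2c1ccc(OC(C)(C)C#C)c2CC=C(C)C | intermediate
14 | Griffinone C, (2S)-7-[(2-methylbut-3-en-2-yl)oxy]-8-(3-methylbut-2-en-1-yl)-2-phenylchroman-4-one | C=CC(C)(C)Oc1ccc2c(c1CC=C(C)C)O[C@H](c1ccccc1)CC2=O | target

Total step count: 9. Longest linear sequence: 9 steps (1 to 14).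

Steps most likely to fail

Step 6. The chiral anion may fail to shield one face of the planar cation, giving low enantiomeric excess. The prenyl-flanked phenol oxygen may also sit poorly in the confined pocket, and the released methanol may slow turnover. The fallback uses known chemistry and moves the source of absolute configuration from the catalyst to a resolution. It sets out from 8 and 9, which are joined through the same quinone methide 10 under an achiral acid, (PhO)2P(O)OH (10 mol %) in toluene at 23 °C. This should give racemic cis-4-methoxy-8-(3-methylbut-2-en-1-yl)-7-[(2-methylbut-3-yn-2-yl)oxy]-2-phenylchroman F1. The conditions of step 7 should turn it into racemic 8-(3-methylbut-2-en-1-yl)-7-[(2-methylbut-3-yn-2-yl)oxy]-2-phenylchroman-4-ol F2, and those of step 8 into racemic 8-(3-methylbut-2-en-1-yl)-7-[(2-methylbut-3-yn-2-yl)oxy]-2-phenylchroman-4-one F3. Preparative HPLC on a cellulose tris(3,5-dimethylphenylcarbamate) phase then separates the enantiomers; the (2S) enantiomer is 13, where the route is rejoined.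

Step 7. The C4 cation may lose a proton from C3 (elimination towards the 2H-chromene) instead of taking up water, or the acid may begin to cleave the tertiary propargyl ether. The fallback uses known chemistry and replaces solvolysis plus alcohol oxidation by one oxidative step. It sets out from 11: DDQ in CH2Cl2/H2O at 0 °C abstracts the hydride at C4, as in the cleavage of alkoxybenzyl ethers. Water adds to the methoxy-stabilised cation and the hemiketal loses methanol, which should give ketone 13 directly. The route is rejoined at 13 without a new compound.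

Step 4. The 4-OH of 5 is flanked by the prenyl group, so ether formation at the tertiary carbon may be slow, and alkylation of the chelated 2-OH or decomposition of the chloride may compete. The fallback makes the hindered tertiary ether last, by a different bond-forming method, and carries the oxygen as a silyl ether in between. It sets out from 5 and returns at 14:
- TIPSCl and imidazole in CH2Cl2 should silylate the 4-OH to 2-hydroxy-3-(3-methylbut-2-en-1-yl)-4-(triisopropylsilyloxy)benzaldehyde F4.
- The conditions of step 5 with 7 should give 2-(dimethoxymethyl)-6-(3-methylbut-2-en-1-yl)-5-(triisopropylsilyloxy)phenol F5.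
- The conditions of step 6 with 9 should give, through the silyloxy-substituted 4-methoxy ortho-quinone methide F6 (not isolated), (2S,4S)-4-methoxy-8-(3-methylbut-2-en-1-yl)-2-phenyl-7-(triisopropylsilyloxy)chroman F7.
- The conditions of step 7 should give (2S,4RS)-8-(3-methylbut-2-en-1-yl)-2-phenyl-7-(triisopropylsilyloxy)chroman-4-ol F8.
- The conditions of step 8 should give (2S)-8-(3-methylbut-2-en-1-yl)-2-phenyl-7-(triisopropylsilyloxy)chroman-4-one F9.
- Bu4NF buffered with AcOH (1:1) in THF at 0 °C, chosen so that no free base opens the flavanone ring, should free (2S)-7-hydroxy-8-(3-methylbut-2-en-1-yl)-2-phenylchroman-4-one F10.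
- Decarboxylative Tsuji–Trost O-allylation with tert-butyl 2-methylbut-3-en-2-yl carbonate and Pd(PPh3)4 (5 mol %) in THF at 0 °C should attach the allyl unit at its more substituted end and give 14.

Further compounds
F1 | step 6 | racemic 2,4-cis-4-methoxy-8-(3-methylbut-2-en-1-yl)-7-[(2-methylbut-3-yn-2-yl)oxy]-2-phenylchroman | COC1CC(c2ccccc2)Oc2c1ccc(OC(C)(C)C#C)c2CC=C(C)C
F2 | step 6 | racemic 8-(3-methylbut-2-en-1-yl)-7-[(2-methylbut-3-yn-2-yl)oxy]-2-phenylchroman-4-ol (C4 epimers) | OC1CC(c2ccccc2)Oc2c1ccc(OC(C)(C)C#C)c2CC=C(C)C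
F3 | step 6 | racemic 8-(3-methylbut-2-en-1-yl)-7-[(2-methylbut-3-yn-2-yl)oxy]-2-phenylchroman-4-one | O=C1CC(c2ccccc2)Oc2c1ccc(OC(C)(C)C#C)c2CC=C(C)C
F0 | step 7 | none | none
F4 | step 4 | 2-hydroxy-3-(3-methylbut-2-en-1-yl)-4-(triisopropylsilyloxy)benzaldehyde | O=Cc1ccc(O[Si](C(C)C)(C(C)C)C(C)C)c(CC=C(C)C)c1O
F5 | step 4 | 2-(dimethoxymethyl)-6-(3-methylbut-2-en-1-yl)-5-(triisopropylsilyloxy)phenol | COC(OC)c1ccc(O[Si](C(C)C)(C(C)C)C(C)C)c(CC=C(C)C)c1O
F6 | step 4 | (6E)-6-(methoxymethylidene)-2-(3-methylbut-2-en-1-yl)-3-(triisopropylsilyloxy)cyclohexa-2,4-dien-1-one (not isolated) | CO/C=C1/C(=O)C(CC=C(C)C)=C(O[Si](C(C)C)(C(C)C)C(C)C)C=C1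
F7 | step 4 | (2S,4S)-4-methoxy-8-(3-methylbut-2-en-1-yl)-2-phenyl-7-(triisopropylsilyloxy)chroman | CO[C@H]1C[C@@H](c2ccccc2)Oc2c1ccc(O[Si](C(C)C)(C(C)C)C(C)C)c2CC=C(C)C
F8 | step 4 | (2S,4RS)-8-(3-methylbut-2-en-1-yl)-2-phenyl-7-(triisopropylsilyloxy)chroman-4-ol | OC1C[C@@H](c2ccccc2)Oc2c1ccc(O[Si](C(C)C)(C(C)C)C(C)C)c2CC=C(C)C
F9 | step 4 | (2S)-8-(3-methylbut-2-en-1-yl)-2-phenyl-7-(triisopropylsilyloxy)chroman-4-one | O=C1C[C@@H](c2ccccc2)Oc2c1ccc(O[Si](C(C)C)(C(C)C)C(C)C)c2CC=C(C)C
F10 | step 4 | (2S)-7-hydroxy-8-(3-methylbut-2-en-1-yl)-2-phenylchroman-4-one | O=C1C[C@@H](c2ccccc2)Oc2c1ccc(O)c2CC=C(C)C
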